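The dihydrobenzofuran is disconnected at C3–C3a: its ring O1–C2–C3–C3a–C7a is read as the contracted pyranone of a (2S)-7-benzyloxy-5-methoxyflavanone, whose carbonyl carbon C4 becomes the exocyclic C3 hydroxymethyl carbon. In one operation, trivalent iodine drives the electron-rich aromatic carbon C4a from C4 to C3, which forms the C3–C3a bond, closes the five-membered ring, sets C3 trans to the C2 aryl group and releases C4 as a methyl ester. The precursor flavanone carries the ring B phenol as a pivalate so that ring B is a poor migrating group. The ester is then reduced and the arene joined to a separately made tetrahydrofuran by B-alkyl Suzuki coupling.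

Key step: step 7

Remarks on the chemistry (assumptions)
- Numbering: flavanone O1, C2, C3, C4, C4a–C8a; dihydrobenzofuran O1, C2, C3, C3a–C7a; tetrahydrofuran O1, C2 (aryl), C3 (CH2OH), C4 (CH2Ar), C5. The target is (2S,3R)-trans in the dihydrobenzofuran and (2R,3S,4S) in the tetrahydrofuran (2,3-trans, 3,4-cis).
- Stereochemical bookkeeping: (2S)-flavanone → (2S,3S)-ester → (2S,3R)-alcohol. The descriptor at C3 changes on reduction by priority only.
- Precursor design: during the key step the ring B phenol is an aryl pivalate, not a silyl ether. A para-silyloxy group would make ring B a good migrating group (isoflavone pathway), would favour acid ionisation of C2–O1 and could be lost in H2SO4, exposing a phenol to the oxidant. The pivalate is removed by the hydride that reduces the ester, so no step is added.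
- Assumption: the sense of induction of t-BuPyOX on the chromone is taken to follow that on carbocyclic enones, which assigns the (R)-ligand to the (S)-flavanone. If the assignment proves reversed, the antipodal ligand is used.

Step 1
Reactants: 1 2',4',6'-trihydroxyacetophenone
Product: 2 1-(4-benzyloxy-2,6-dihydroxyphenyl)ethanone
Conditions: BnBr (1.0 equiv), K2CO3 (1.1 equiv), DMF, 0 °C to rt
Reagents that add atoms: benzyl bromide, BrCc1ccccc1
Why: Williamson etherification, in which the 4'-hydroxyl (para to the acetyl group and the only one not hydrogen-bonded to the carbonyl) is the most acidic and should be alkylated first by one equivalent of halide.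

Step 2
Reactants: 2 1-(4-benzyloxy-2,6-dihydroxyphenyl)ethanone
Product: 3 1-(4-benzyloxy-2-hydroxy-6-methoxyphenyl)ethanone
Conditions: Me2SO4 (1.05 equiv), K2CO3, acetone, reflux
Reagents that add atoms: dimethyl sulfate, COS(=O)(=O)OC
Why: Williamson O-methylation of one of two equivalent hydroxyls, after which the last hydroxyl is locked in a hydrogen bond to the carbonyl and should resist one equivalent of reagent.

Step 3
Reactants: 3 1-(4-benzyloxy-2-hydroxy-6-methoxyphenyl)ethanone
Product: 5 7-benzyloxy-5-methoxy-4H-chromen-4-one, via enaminone 4 (not isolated)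
Conditions: Me2NCH(OMe)2, toluene, 95 °C; concentrate; then conc. HCl, CH2Cl2, rt to 40 °C
Reagents that add atoms: N,N-dimethylformamide dimethyl acetal, COC(OC)N(C)C
Why: Condensation of the methyl ketone with the amide acetal gives the enaminone, and acid then promotes addition of the phenol and loss of dimethylamine (standard chromone synthesis).

Step 4
Reactants: 6 2-methoxy-4-(4,4,5,5-tetramethyl-1,3,2-dioxaborolan-2-yl)phenol
Product: 7 2-methoxy-4-(4,4,5,5-tetramethyl-1,3,2-dioxaborolan-2-yl)phenyl pivalate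
Conditions: PivCl, Et3N, DMAP (cat.), CH2Cl2, 0 °C to rt
Reagents that add atoms: pivaloyl chloride, CC(C)(C)C(Cl)=O
Why: DMAP-catalysed acylation of the phenol, to which the pinacol boronate is inert.

Step 5
Reactants: 7 2-methoxy-4-(4,4,5,5-tetramethyl-1,3,2-dioxaborolan-2-yl)phenyl pivalate
Product: 8 [3-methoxy-4-(pivaloyloxy)phenyl]boronic acid
Conditions: NaIO4, NH4OAc, acetone/H2O, rt
Reagents that add atoms: water, O
Why: Periodate cleavage of the released pinacol drives hydrolysis of the boronic ester to the free boronic acid under near-neutral conditions that a hindered aryl ester should survive.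

Step 6
Reactants: 5 7-benzyloxy-5-methoxy-4H-chromen-4-one; 8 [3-methoxy-4-(pivaloyloxy)phenyl]boronic acid
Product: 9 4-[(2S)-7-benzyloxy-5-methoxy-4-oxochroman-2-yl]-2-methoxyphenyl pivalate
Conditions: Pd(OCOCF3)2 (5 mol %), (R)-t-BuPyOX (6 mol %), NH4PF6 (30 mol %), H2O (5 equiv), ClCH2CH2Cl, 60 °C
Reagents that add atoms: none
Why: Catalytic asymmetric conjugate addition of an arylboronic acid to a chromone by a cationic divalent palladium pyridine-oxazoline complex, in which the aryl-palladium species inserts C2=C3 on the face left open by the tert-butyl group of the ligand (this sets C2) and water protonates the palladium enolate.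

Step 7
Reactants: 9 4-[(2S)-7-benzyloxy-5-methoxy-4-oxochroman-2-yl]-2-methoxyphenyl pivalate
Product: 13 methyl (2S,3S)-6-benzyloxy-4-methoxy-2-[3-methoxy-4-(pivaloyloxy)phenyl]-2,3-dihydrobenzofuran-3-carboxylate, via methyl enol ether 10 (not isolated), via iodane ketal 11 (not isolated), via trimethyl orthoester 12 (not isolated)
Conditions: PhI(OAc)2 (1.3 equiv), conc. H2SO4 (0.5 equiv), HC(OMe)3, 0 °C to rt; aq. NaHCO3
Reagents that add atoms: trimethyl orthoformate, COC(OC)OC
Why: Acid and orthoformate should convert the C4 ketone into enol ether 10, trivalent iodine then adds to C3 anti to the C2 aryl group with methanol capture at C4 to give 11, and loss of iodobenzene is assisted by anti-periplanar 1,2-migration of the aromatic carbon C4a from C4 to C3, the two ketal oxygens stabilising the dialkoxycarbenium ion that is captured as orthoester 12 and hydrolysed to the methyl ester on work-up. The closest known reaction type is the oxidative ring contraction of flavanones to trans-2-aryl-2,3-dihydrobenzofuran-3-carboxylates with PhI(OAc)2 or Tl(NO3)3 in trimethyl orthoformate, a semipinacol-type 1,2-aryl shift. The dihydrofuran ring O1–C2–C3–C3a–C7a is closed by ring contraction and not by cyclisation of an open chain: the ipso carbon bridges C4 and C3 in a phenonium-like transition state (formally 3-exo-tet) and the C4–C4a bond then breaks. C3 is the new stereocenter and is controlled by C2, because iodination anti to the equatorial aryl group followed by inversion at C3 places the ester trans to the aryl group and the epimerisable ester backs this up, while C2 is not involved and stays (S). The step needs migration of C4a in preference to proton loss from C3 (flavone) and to migration of ring B from C2 (isoflavone); the 5-methoxy and 7-benzyloxy groups ortho and para to C4a raise its migratory aptitude, and the electron-withdrawing pivalate lowers that of ring B and disfavours acid ionisation of C2–O1.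

Step 8
Reactants: 13 methyl (2S,3S)-6-benzyloxy-4-methoxy-2-[3-methoxy-4-(pivaloyloxy)phenyl]-2,3-dihydrobenzofuran-3-carboxylate
Product: 14 4-[(2S,3R)-6-benzyloxy-3-(hydroxymethyl)-4-methoxy-2,3-dihydrobenzofuran-2-yl]-2-methoxyphenol
Conditions: LiAlH4, THF, 0 °C; then H2O, aq. NaOH
Reagents that add atoms: none
Why: Hydride reduction of the methyl ester to the primary alcohol with reductive cleavage of the aryl pivalate in the same operation, neither stereocenter being touched.

Step 9
Reactants: 14 4-[(2S,3R)-6-benzyloxy-3-(hydroxymethyl)-4-methoxy-2,3-dihydrobenzofuran-2-yl]-2-methoxyphenol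
Product: 15 (2S,3R)-6-benzyloxy-4-methoxy-2-[3-methoxy-4-(triisopropylsilyloxy)phenyl]-3-[(triisopropylsilyloxy)methyl]-2,3-dihydrobenzofuran
Conditions: TIPSCl (2.5 equiv), imidazole, DMF, rt to 40 °C
Reagents that add atoms: triisopropylsilyl chloride, CC(C)[Si](Cl)(C(C)C)C(C)C
Why: Imidazole-promoted silylation of the phenol and the primary alcohol, the hindered silyl ethers being chosen to survive the aqueous base of the later coupling.

Step 10
Reactants: 15 (2S,3R)-6-benzyloxy-4-methoxy-2-[3-methoxy-4-(triisopropylsilyloxy)phenyl]-3-[(triisopropylsilyloxy)methyl]-2,3-dihydrobenzofuran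
Product: 16 (2S,3R)-4-methoxy-2-[3-methoxy-4-(triisopropylsilyloxy)phenyl]-3-[(triisopropylsilyloxy)methyl]-2,3-dihydrobenzofuran-6-ol
Conditions: H2 (1 atm), 10% Pd/C, EtOAc, rt
Reagents that add atoms: none
Why: Hydrogenolysis of the benzyl aryl ether, which at 1 atm and room temperature should be much faster than cleavage of the cyclic benzylic C2–O1 bond.

Step 11
Reactants: 16 (2S,3R)-4-methoxy-2-[3-methoxy-4-(triisopropylsilyloxy)phenyl]-3-[(triisopropylsilyloxy)methyl]-2,3-dihydrobenzofuran-6-ol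
Product: 17 (2S,3R)-4-methoxy-2-[3-methoxy-4-(triisopropylsilyloxy)phenyl]-3-[(triisopropylsilyloxy)methyl]-2,3-dihydrobenzofuran-6-yl trifluoromethanesulfonate
Conditions: PhNTf2, Et3N, DMAP (cat.), CH2Cl2, 0 °C to rt
Reagents that add atoms: N-phenylbis(trifluoromethanesulfonimide), O=S(=O)(N(c1ccccc1)S(=O)(=O)C(F)(F)F)C(F)(F)F
Why: Sulfonylation of the only free phenol with a mild triflyl donor gives the aryl triflate needed for cross-coupling.

Step 12
Reactants: 18 isovanillin (3-hydroxy-4-methoxybenzaldehyde)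
Product: 19 4-methoxy-3-(triisopropylsilyloxy)benzaldehyde
Conditions: TIPSCl, imidazole, DMF, rt
Reagents that add atoms: triisopropylsilyl chloride, CC(C)[Si](Cl)(C(C)C)C(C)C
Why: Standard silylation of a phenol, the silyl ether being removable at the end under non-acidic conditions.

Step 13
Reactants: 19 4-methoxy-3-(triisopropylsilyloxy)benzaldehyde
Product: 20 rac-1-[4-methoxy-3-(triisopropylsilyloxy)phenyl]prop-2-en-1-ol
Conditions: CH2=CHMgBr, THF, −78 to 0 °C; aq. NH4Cl
Reagents that add atoms: vinylmagnesium bromide, C=C[Mg]Br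
Why: Grignard addition to the aldehyde gives the racemic secondary allylic alcohol.

Step 14
Reactants: 20 rac-1-[4-methoxy-3-(triisopropylsilyloxy)phenyl]prop-2-en-1-ol
Product: 21 (R)-1-[4-methoxy-3-(triisopropylsilyloxy)phenyl]prop-2-en-1-ol
Conditions: Ti(OiPr)4 (0.15 equiv), D-(−)-DIPT (0.2 equiv), t-BuOOH (0.6 equiv), 4 Å MS, CH2Cl2, −20 °C
Reagents that add atoms: none
Why: Sharpless kinetic resolution, in which the D-(−)-tartrate catalyst should epoxidise the (S)-alcohol much faster so that the (R)-alcohol, whose stereocenter becomes C2 of the tetrahydrofuran, is recovered at a little over half conversion.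

Step 15
Reactants: 21 (R)-1-[4-methoxy-3-(triisopropylsilyloxy)phenyl]prop-2-en-1-ol
Product: 22 triisopropyl{2-methoxy-5-[(1R)-1-(prop-2-yn-1-yloxy)prop-2-en-1-yl]phenoxy}silane
Conditions: NaH, propargyl bromide, Bu4NI (cat.), THF/DMF, 0 °C to rt
Reagents that add atoms: propargyl bromide, C#CCBr
Why: Williamson etherification of the sodium alkoxide, which does not touch the stereocenter.

Step 16
Reactants: 22 triisopropyl{2-methoxy-5-[(1R)-1-(prop-2-yn-1-yloxy)prop-2-en-1-yl]phenoxy}silane
Product: 23 triisopropyl{2-methoxy-5-[(S)-(oxiran-2-yl)(prop-2-yn-1-yloxy)methyl]phenoxy}silane (both epoxide epimers; benzylic center spatially as in 22)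
Conditions: mCPBA, NaHCO3, CH2Cl2, rt
Reagents that add atoms: 3-chloroperbenzoic acid, O=C(OO)c1cccc(Cl)c1
Why: Prilezhaev epoxidation of the terminal alkene, which is more reactive towards peracid than the terminal alkyne, the epoxide epimers being carried on together because that stereocenter is erased in the next step.

Step 17
Reactants: 23 triisopropyl{2-methoxy-5-[(S)-(oxiran-2-yl)(prop-2-yn-1-yloxy)methyl]phenoxy}silane
Product: 24 [(2R,3S)-2-[4-methoxy-3-(triisopropylsilyloxy)phenyl]-4-methylenetetrahydrofuran-3-yl]methanol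
Conditions: Cp2TiCl2 (2.5 equiv), Zn dust, THF, rt; then 1 M aq. HCl, 0 °C, brief
Reagents that add atoms: none
Why: Reductive epoxide opening by Cp2TiCl (trivalent titanium) gives the secondary β-titanoxy radical from either epoxide epimer, which closes 5-exo-dig onto the alkyne and sets C3 trans to the C2 aryl group because both substituents sit pseudo-equatorial in the ring-closing transition state.

Step 18
Reactants: 24 [(2R,3S)-2-[4-methoxy-3-(triisopropylsilyloxy)phenyl]-4-methylenetetrahydrofuran-3-yl]methanol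
Product: 25 triisopropyl{[(2R,3S)-2-[4-methoxy-3-(triisopropylsilyloxy)phenyl]-4-methylenetetrahydrofuran-3-yl]methoxy}silane
Conditions: TIPSCl, imidazole, DMF, rt
Reagents that add atoms: triisopropylsilyl chloride, CC(C)[Si](Cl)(C(C)C)C(C)C
Why: Silylation of the primary alcohol, the bulky group next to C4 reinforcing the facial bias of the hydroboration that follows.

Step 19
Reactants: 25 triisopropyl{[(2R,3S)-2-[4-methoxy-3-(triisopropylsilyloxy)phenyl]-4-methylenetetrahydrofuran-3-yl]methoxy}silane; 17 (2S,3R)-4-methoxy-2-[3-methoxy-4-(triisopropylsilyloxy)phenyl]-3-[(triisopropylsilyloxy)methyl]-2,3-dihydrobenzofuran-6-yl trifluoromethanesulfonate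
Product: 27 tetrakis(triisopropylsilyl) ether of 28, via alkylborane 26 (not isolated)
Conditions: 9-BBN dimer, THF, 0 °C to rt; then 17, Pd(dppf)Cl2 (5 mol %), 3 M aq. K3PO4, THF/DMF, 60 °C
Reagents that add atoms: none
Why: Hydroboration then B-alkyl Suzuki–Miyaura coupling, in which 9-BBN places boron on the terminal carbon and hydrogen on C4 from the face opposite the C3 silyloxymethyl group (this sets the 3,4-cis relationship) and the primary alkylborane couples with the aryl triflate.

Step 20
Reactants: 27 tetrakis(triisopropylsilyl) ether of 28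
Product: 28 4-[(2S,3R)-6-{[(3S,4S,5R)-5-(3-hydroxy-4-methoxyphenyl)-4-(hydroxymethyl)tetrahydrofuran-3-yl]methyl}-3-(hydroxymethyl)-4-methoxy-2,3-dihydrobenzofuran-2-yl]-2-methoxyphenol (target)
Conditions: Bu4NF, AcOH (1:1), THF, 0 °C to rt; aq. NH4Cl
Reagents that add atoms: none
Why: Fluoride cleavage of the two aryl and two alkyl silyl ethers, buffered with acetic acid so that the p-hydroxybenzylic ethers are not left as free phenoxides.

Compound list
1 | 2',4',6'-trihydroxyacetophenone | CC(=O)c1c(O)cc(O)cc1O | starting material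
2 | 1-(4-benzyloxy-2,6-dihydroxyphenyl)ethanone | CC(=O)c1c(O)cc(OCc2ccccc2)cc1O | intermediate
3 | 1-(4-benzyloxy-2-hydroxy-6-methoxyphenyl)ethanone | COc1cc(OCc2ccccc2)cc(O)c1C(C)=O | intermediate
4 | (E)-1-(4-benzyloxy-2-hydroxy-6-methoxyphenyl)-3-(dimethylamino)prop-2-en-1-one | COc1cc(OCc2ccccc2)cc(O)c1C(=O)/C=C/N(C)C | intermediate (not isolated)
5 | 7-benzyloxy-5-methoxy-4H-chromen-4-one | COc1cc(OCc3ccccc3)cc2occc(=O)c12 | intermediate
6 | 2-methoxy-4-(4,4,5,5-tetramethyl-1,3,2-dioxaborolan-2-yl)phenol | COc1cc(B2OC(C)(C)C(C)(C)O2)ccc1O | starting material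
7 | 2-methoxy-4-(4,4,5,5-tetramethyl-1,3,2-dioxaborolan-2-yl)phenyl pivalate | COc1cc(B2OC(C)(C)C(C)(C)O2)ccc1OC(=O)C(C)(C)C | intermediate
8 | [3-methoxy-4-(pivaloyloxy)phenyl]boronic acid | COc1cc(B(O)O)ccc1OC(=O)C(C)(C)C | intermediate
9 | 4-[(2S)-7-benzyloxy-5-methoxy-4-oxochroman-2-yl]-2-methoxyphenyl pivalate, the (S)-flavanone | COc1cc(OCc3ccccc3)cc2c1C(=O)C[C@@H](c1ccc(OC(=O)C(C)(C)C)c(OC)c1)O2 | intermediate
10 | 4-[(2S)-7-benzyloxy-4,5-dimethoxy-2H-chromen-2-yl]-2-methoxyphenyl pivalate | COc1cc(OCc3ccccc3)cc2c1C(OC)=C[C@@H](c1ccc(OC(=O)C(C)(C)C)c(OC)c1)O2 | intermediate (not isolated)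
11 | 4-{(2R,3R)-3-[acetoxy(phenyl)-λ3-iodanyl]-7-benzyloxy-4,4,5-trimethoxychroman-2-yl}-2-methoxyphenyl pivalate (iodine trans to the aryl group; C2 spatially as in 9) | COc1cc(OCc3ccccc3)cc2c1C(OC)(OC)[C@H]([I](OC(C)=O)c1ccccc1)[C@@H](c1ccc(OC(=O)C(C)(C)C)c(OC)c1)O2 | intermediate (not isolated)
12 | 4-[(2S,3S)-6-benzyloxy-4-methoxy-3-(trimethoxymethyl)-2,3-dihydrobenzofuran-2-yl]-2-methoxyphenyl pivalate | COc1cc(OCc3ccccc3)cc2c1[C@H](C(OC)(OC)OC)[C@@H](c1ccc(OC(=O)C(C)(C)C)c(OC)c1)O2 | intermediate (not isolated)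
13 | methyl (2S,3S)-6-benzyloxy-4-methoxy-2-[3-methoxy-4-(pivaloyloxy)phenyl]-2,3-dihydrobenzofuran-3-carboxylate (2,3-trans) | COc1cc(OCc3ccccc3)cc2c1[C@H](C(=O)OC)[C@@H](c1ccc(OC(=O)C(C)(C)C)c(OC)c1)O2 | intermediate
14 | 4-[(2S,3R)-6-benzyloxy-3-(hydroxymethyl)-4-methoxy-2,3-dihydrobenzofuran-2-yl]-2-methoxyphenol | COc1cc(OCc3ccccc3)cc2c1[C@H](CO)[C@@H](c1ccc(O)c(OC)c1)O2 | intermediate
15 | (2S,3R)-6-benzyloxy-4-methoxy-2-[3-methoxy-4-(triisopropylsilyloxy)phenyl]-3-[(triisopropylsilyloxy)methyl]-2,3-dihydrobenzofuran | COc1cc(OCc3ccccc3)cc2c1[C@H](CO[Si](C(C)C)(C(C)C)C(C)C)[C@@H](c1ccc(O[Si](C(C)C)(C(C)C)C(C)C)c(OC)c1)O2 | intermediate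
16 | (2S,3R)-4-methoxy-2-[3-methoxy-4-(triisopropylsilyloxy)phenyl]-3-[(triisopropylsilyloxy)methyl]-2,3-dihydrobenzofuran-6-ol | COc1cc(O)cc2c1[C@H](CO[Si](C(C)C)(C(C)C)C(C)C)[C@@H](c1ccc(O[Si](C(C)C)(C(C)C)C(C)C)c(OC)c1)O2 | intermediate
17 | (2S,3R)-4-methoxy-2-[3-methoxy-4-(triisopropylsilyloxy)phenyl]-3-[(triisopropylsilyloxy)methyl]-2,3-dihydrobenzofuran-6-yl trifluoromethanesulfonate | COc1cc(OS(=O)(=O)C(F)(F)F)cc2c1[C@H](CO[Si](C(C)C)(C(C)C)C(C)C)[C@@H](c1ccc(O[Si](C(C)C)(C(C)C)C(C)C)c(OC)c1)O2 | intermediate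
18 | isovanillin (3-hydroxy-4-methoxybenzaldehyde) | COc1ccc(C=O)cc1O | starting material
19 | 4-methoxy-3-(triisopropylsilyloxy)benzaldehyde | COc1ccc(C=O)cc1O[Si](C(C)C)(C(C)C)C(C)C | intermediate
20 | rac-1-[4-methoxy-3-(triisopropylsilyloxy)phenyl]prop-2-en-1-ol | COc1ccc(C(O)C=C)cc1O[Si](C(C)C)(C(C)C)C(C)C | intermediate
21 | (R)-1-[4-methoxy-3-(triisopropylsilyloxy)phenyl]prop-2-en-1-ol | C=C[C@@H](O)c1ccc(OC)c(O[Si](C(C)C)(C(C)C)C(C)C)c1 | intermediate
22 | triisopropyl{2-methoxy-5-[(1R)-1-(prop-2-yn-1-yloxy)prop-2-en-1-yl]phenoxy}silane | C=C[C@@H](OCC#C)c1ccc(OC)c(O[Si](C(C)C)(C(C)C)C(C)C)c1 | intermediate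
23 | triisopropyl{2-methoxy-5-[(S)-(oxiran-2-yl)(prop-2-yn-1-yloxy)methyl]phenoxy}silane (both epoxide epimers) | C1OC1[C@@H](OCC#C)c1ccc(OC)c(O[Si](C(C)C)(C(C)C)C(C)C)c1 | intermediate
24 | [(2R,3S)-2-[4-methoxy-3-(triisopropylsilyloxy)phenyl]-4-methylenetetrahydrofuran-3-yl]methanol | COc1ccc([C@@H]2OCC(=C)[C@H]2CO)cc1O[Si](C(C)C)(C(C)C)C(C)C | intermediate
25 | triisopropyl{[(2R,3S)-2-[4-methoxy-3-(triisopropylsilyloxy)phenyl]-4-methylenetetrahydrofuran-3-yl]methoxy}silane | COc1ccc([C@@H]2OCC(=C)[C@H]2CO[Si](C(C)C)(C(C)C)C(C)C)cc1O[Si](C(C)C)(C(C)C)C(C)C | intermediate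
26 | 9-{[(3S,4S,5R)-5-[4-methoxy-3-(triisopropylsilyloxy)phenyl]-4-[(triisopropylsilyloxy)methyl]tetrahydrofuran-3-yl]methyl}-9-borabicyclo[3.3.1]nonane | COc1ccc([C@@H]2OC[C@@H](CB3C4CCCC3CCC4)[C@H]2CO[Si](C(C)C)(C(C)C)C(C)C)cc1O[Si](C(C)C)(C(C)C)C(C)C | intermediate (not isolated)
27 | tetrakis(triisopropylsilyl) ether of 28 (both phenols and both primary alcohols silylated; dihydrobenzofuran 2S,3R; tetrahydrofuran 2R,3S,4S) | COc1ccc([C@@H]2OC[C@@H](Cc3cc(OC)c4c(c3)O[C@H](c3ccc(O[Si](C(C)C)(C(C)C)C(C)C)c(OC)c3)[C@H]4CO[Si](C(C)C)(C(C)C)C(C)C)[C@H]2CO[Si](C(C)C)(C(C)C)C(C)C)cc1O[Si](C(C)C)(C(C)C)C(C)C | intermediate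
28 | 4-[(2S,3R)-6-{[(3S,4S,5R)-5-(3-hydroxy-4-methoxyphenyl)-4-(hydroxymethyl)tetrahydrofuran-3-yl]methyl}-3-(hydroxymethyl)-4-methoxy-2,3-dihydrobenzofuran-2-yl]-2-methoxyphenol | COc1ccc([C@@H]2OC[C@@H](Cc3cc(OC)c4c(c3)O[C@H](c3ccc(O)c(OC)c3)[C@H]4CO)[C@H]2CO)cc1O | target

Total step count: 20.
Longest linear sequence: 11 steps (steps 1, 2, 3, 6, 7, 8, 9, 10, 11, 19, 20, from 1 to 28). The boronic acid branch (steps 4–5) and the tetrahydrofuran branch (steps 12–18) are convergent.

Steps most likely to fail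

Step 7 (oxidative ring contraction). The C3 iodane may lose a proton to give the flavone instead of rearranging. Ring B may migrate in place of C4a. The electron-rich ring A may be attacked by the oxidant, or the acid may open C2–O1 and erode the C2 configuration. The fallback makes the same C3–C3a bond by a Wolff ring contraction, setting out from 9 and returning at 13. Kinetic enolisation of 9 with LiN(SiMe3)2 at −78 °C and acylation with CF3CO2CH2CF3 should give the 3-trifluoroacetyl flavanone F1. MsN3 and Et3N in aqueous MeCN (detrifluoroacetylative diazo transfer) should convert it into the 3-diazoflavanone F2. Irradiation at 350 nm in MeOH should expel N2 with migration of C4a to C3 and give the ring-contracted ketene F3, which adds MeOH to give the ester as a mixture rich in the cis ester F4. DBU in toluene should equilibrate the C3 epimers to the trans ester, which is 13.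

Step 19 (hydroboration and B-alkyl Suzuki coupling). Hydroboration may be poorly face-selective at C4, since the C2 aryl group lies on the face that the C3 substituent leaves open. Transmetallation of the alkylborane may also be slow, so that the triflate is hydrolysed or reduced. The fallback builds the tetrahydrofuran on the arene, setting out from 17 and 23 and returning at 28. Sonogashira coupling (Pd(PPh3)4, CuI, Et3N, DMF, 60 °C) should give the aryl alkyne F5. Cp2TiCl (from Cp2TiCl2 and Zn) opens the epoxide, and the C3 radical closes 5-exo-dig to the 2,3-trans 4-arylmethylidene tetrahydrofuran F6. Hydrogenation over Pd/C in EtOAc should add hydrogen to the exocyclic alkene from the face opposite the C3 hydroxymethyl group and give the 3,4-cis tris-silyl ether F7. Bu4NF/AcOH as in step 20 then gives 28.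

Step 6 (asymmetric conjugate addition). The 5,7-dialkoxychromone is a deactivated acceptor, so insertion may be slow, protodeboronation of 8 may compete, and the enantioselectivity may erode. The fallback avoids the conjugate addition, setting out from 3 and returning at 9. Vanillin is acylated (PivCl, Et3N) to 4-formyl-2-methoxyphenyl pivalate F8. Claisen–Schmidt condensation with 3 mediated by BF3·OEt2 in dioxane should give the 2'-hydroxychalcone F9. NaOAc in refluxing EtOH closes it by oxa-Michael addition to the racemic flavanone F10. Preparative HPLC on a cellulose tris(3,5-dimethylphenylcarbamate) phase separates the (S)-enantiomer, which is 9.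

Further compounds
F1 | step 7 | 4-[(2S)-7-benzyloxy-5-methoxy-4-oxo-3-(trifluoroacetyl)chroman-2-yl]-2-methoxyphenyl pivalate (C3 epimers or enol) | COc1cc(OCc3ccccc3)cc2c1C(=O)C(C(=O)C(F)(F)F)[C@@H](c1ccc(OC(=O)C(C)(C)C)c(OC)c1)O2
F2 | step 7 | 4-(7-benzyloxy-3-diazo-5-methoxy-4-oxochroman-2-yl)-2-methoxyphenyl pivalate (C2 spatially as in 9) | COc1cc(OCc3ccccc3)cc2c1C(=O)C(=[N+]=[N-])[C@@H](c1ccc(OC(=O)C(C)(C)C)c(OC)c1)O2
F3 | step 7 | 4-[6-benzyloxy-4-methoxy-3-(oxomethylidene)-2,3-dihydrobenzofuran-2-yl]-2-methoxyphenyl pivalate (ketene; C2 spatially as in 9) | COc1cc(OCc3ccccc3)cc2c1C(=C=O)[C@@H](c1ccc(OC(=O)C(C)(C)C)c(OC)c1)O2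
F4 | step 7 | methyl (2S,3R)-6-benzyloxy-4-methoxy-2-[3-methoxy-4-(pivaloyloxy)phenyl]-2,3-dihydrobenzofuran-3-carboxylate (2,3-cis epimer of 13) | COc1cc(OCc3ccccc3)cc2c1[C@@H](C(=O)OC)[C@@H](c1ccc(OC(=O)C(C)(C)C)c(OC)c1)O2
F5 | step 19 | (2S,3R)-4-methoxy-2-[3-methoxy-4-(triisopropylsilyloxy)phenyl]-6-{3-[(S)-[4-methoxy-3-(triisopropylsilyloxy)phenyl](oxiran-2-yl)methoxy]prop-1-yn-1-yl}-3-[(triisopropylsilyloxy)methyl]-2,3-dihydrobenzofuran (both epoxide epimers) | COc1cc(C#CCO[C@@H](c4ccc(OC)c(O[Si](C(C)C)(C(C)C)C(C)C)c4)C4CO4)cc2c1[C@H](CO[Si](C(C)C)(C(C)C)C(C)C)[C@@H](c1ccc(O[Si](C(C)C)(C(C)C)C(C)C)c(OC)c1)O2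
F6 | step 19 | [(2R,3S)-2-[4-methoxy-3-(triisopropylsilyloxy)phenyl]-4-({(2S,3R)-4-methoxy-2-[3-methoxy-4-(triisopropylsilyloxy)phenyl]-3-[(triisopropylsilyloxy)methyl]-2,3-dihydrobenzofuran-6-yl}methylidene)tetrahydrofuran-3-yl]methanol (alkene isomers) | COc1ccc([C@@H]2OCC(=Cc3cc(OC)c4c(c3)O[C@H](c3ccc(O[Si](C(C)C)(C(C)C)C(C)C)c(OC)c3)[C@H]4CO[Si](C(C)C)(C(C)C)C(C)C)[C@H]2CO)cc1O[Si](C(C)C)(C(C)C)C(C)C
F7 | step 19 | tris(triisopropylsilyl) ether of 28 with the tetrahydrofuran hydroxymethyl group free | COc1ccc([C@@H]2OC[C@@H](Cc3cc(OC)c4c(c3)O[C@H](c3ccc(O[Si](C(C)C)(C(C)C)C(C)C)c(OC)c3)[C@H]4CO[Si](C(C)C)(C(C)C)C(C)C)[C@H]2CO)cc1O[Si](C(C)C)(C(C)C)C(C)C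
F8 | step 6 | 4-formyl-2-methoxyphenyl pivalate | COc1cc(C=O)ccc1OC(=O)C(C)(C)C
F9 | step 6 | 4-[(E)-3-(4-benzyloxy-2-hydroxy-6-methoxyphenyl)-3-oxoprop-1-en-1-yl]-2-methoxyphenyl pivalate | COc1cc(OCc2ccccc2)cc(O)c1C(=O)/C=C/c1ccc(OC(=O)C(C)(C)C)c(OC)c1
F10 | step 6 | rac-4-(7-benzyloxy-5-methoxy-4-oxochroman-2-yl)-2-methoxyphenyl pivalate | COc1cc(OCc3ccccc3)cc2c1C(=O)CC(c1ccc(OC(=O)C(C)(C)C)c(OC)c1)O2
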